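## Retrosynthetic overview

1. The target is reached by 8-O-methacrylation and 10-O-acetylation of a macrocyclic 8,10-diol butenolide, which is carried as its acetonide.
2. The 10-membered carbocycle (C6–C7 bond) and then the butenolide are closed in one flask: a C7 nitronate adds to a Z-enal, the aldolate lactonizes, and loss of HNO2 gives C7=C11. The nitro carbon C7 is a linchpin that bonds to both C8 and C6 and then disappears.
3. The C7–C8 bond comes from a catalytic asymmetric nitroaldol of a β-hydroxy aldehyde with a nitro ester that carries C7, C11, C12 and C13 (CH2OAc).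
4. The C9–C10 bond comes from an organocatalytic aldol of acetaldehyde with a 1,2-diketone; this sets the first stereocenter (C10).
5. The diketone comes from nerol (C1–C6, Z-alkene already in place) by ozonolysis, acetyl-anion addition and oxidation.

Convention used: germacranolide numbering (C1 ketone, C4=C5 Z-alkene, C6 lactone carbinol, C7=C11 butenolide alkene, C8 methacrylate carbinol, C10 tertiary acetate, C12 lactone carbonyl, C13 CH2OAc); the target is 6R,8S,10R. Racemic centers that appear before step 7 (C11 in the nitro ester, C1 in the acyloin) are erased later.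

## Route

Step 1
Reactants: 1 methyl 3-nitropropanoate
Product: 3 methyl 2-(hydroxymethyl)-3-nitropropanoate (racemic), via dilithio dianion 2 (not isolated)
Conditions: LDA (2.1 equiv), THF/DMPU, −78 °C; CH2O (gas), −78 °C; AcOH
Reagents that add atoms: formaldehyde, C=O
Why: Double deprotonation gives the ester enolate/nitronate dianion, whose ester α-carbon is the more nucleophilic site, so the aldol addition to formaldehyde (dianion hydroxymethylation) occurs at C11.

Step 2
Reactants: 3 methyl 2-(hydroxymethyl)-3-nitropropanoate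
Product: 4 methyl 3-acetoxy-2-(nitromethyl)propanoate (racemic)
Conditions: Ac2O, pyridine, 0 °C
Reagents that add atoms: acetic anhydride, CC(=O)OC(C)=O
Why: O-Acetylation of a primary alcohol under weakly basic conditions that do not trigger loss of HNO2 from the β-nitro ester.

Step 3
Reactants: 5 nerol
Product: 6 neryl triethylsilyl ether
Conditions: TESCl, imidazole, CH2Cl2, 0 °C
Reagents that add atoms: chlorotriethylsilane, CC[Si](CC)(CC)Cl
Why: Silyl ether protection of the primary allylic alcohol masks C6–OH through the organolithium, oxidation and amine-catalyzed steps.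

Step 4
Reactants: 6 neryl triethylsilyl ether
Product: 8 (4Z)-4-methyl-6-(triethylsilyloxy)hex-4-enal, via secondary ozonide 7 (not isolated)
Conditions: O3 (1.0 equiv, Sudan Red 7B end point), CH2Cl2, −78 °C; Me2S, −78 °C to rt
Reagents that add atoms: ozone, [O-][O+]=O
Why: Chemoselective ozonolysis cleaves the more electron-rich isolated trisubstituted alkene in preference to the alkene deactivated by the allylic silyloxy group, so the Z-alkene survives.

Step 5
Reactants: 8 (4Z)-4-methyl-6-(triethylsilyloxy)hex-4-enal; 9 ethyl vinyl ether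
Product: 11 (6Z)-3-hydroxy-6-methyl-8-(triethylsilyloxy)oct-6-en-2-one (racemic), via enol ether carbinol 10 (not isolated)
Conditions: 9, t-BuLi, THF, −78 to 0 °C; 8, −78 °C; then 0.02 M HCl, THF/H2O, 0 °C, 10 min
Reagents that add atoms: water, O
Why: 1-Ethoxyvinyllithium (acyl anion equivalent) adds to the aldehyde and brief mild-acid hydrolysis of the enol ether, much faster than silyl ether cleavage, unveils the methyl ketone (acyloin synthesis).

Step 6
Reactants: 11 (6Z)-3-hydroxy-6-methyl-8-(triethylsilyloxy)oct-6-en-2-one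
Product: 12 (6Z)-6-methyl-8-(triethylsilyloxy)oct-6-ene-2,3-dione
Conditions: Dess–Martin periodinane, CH2Cl2, 0 °C to rt
Reagents that add atoms: none
Why: Dess–Martin oxidation converts the acyloin into the 1,2-diketone without touching the silyl ether or the alkene.

Step 7
Reactants: 12 (6Z)-6-methyl-8-(triethylsilyloxy)oct-6-ene-2,3-dione; 13 acetaldehyde
Product: 14 (3R,7Z)-3-hydroxy-3,7-dimethyl-4-oxo-9-(triethylsilyloxy)non-7-enal
Conditions: 13 (5 equiv), (S)-α,α-bis[3,5-bis(trifluoromethyl)phenyl]-2-pyrrolidinemethanol (20 mol%; enantiomer chosen to give 10R), NMP, 4 °C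
Reagents that add atoms: none
Why: Direct organocatalytic cross-aldol by enamine catalysis: the acetaldehyde enamine attacks the less hindered acetyl carbonyl of the diketone on the face fixed by hydrogen bonding to the catalyst hydroxyl, setting the 10R tertiary alcohol as the first stereocenter.

Step 8
Reactants: 14 (3R,7Z)-3-hydroxy-3,7-dimethyl-4-oxo-9-(triethylsilyloxy)non-7-enal; 4 methyl 3-acetoxy-2-(nitromethyl)propanoate
Product: 15 methyl (4S,6R,10Z)-2-(acetoxymethyl)-4,6-dihydroxy-6,10-dimethyl-3-nitro-7-oxo-12-(triethylsilyloxy)dodec-10-enoate (C2/C3 epimer mixture)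
Conditions: 4 (1.5 equiv), valine-derived P-spiro tetraaminophosphonium chloride (5 mol%; enantiomer that adds to the Re face), KOtBu (5 mol%), THF, −78 °C
Reagents that add atoms: none
Why: Catalytic asymmetric nitroaldol (Henry) reaction: the chiral phosphonium nitronate ion pair adds to the Re face of the unhindered aldehyde, far more reactive than the hindered ketone, setting 8S under catalyst control while the C7 and C11 mixtures are erased in step 11.

Step 9
Reactants: 15 nitro diol from step 8
Product: 16 methyl 3-acetoxy-2-{nitro[(4S,6R)-2,2,6-trimethyl-6-[(4Z)-4-methyl-6-(triethylsilyloxy)hex-4-enoyl]-1,3-dioxan-4-yl]methyl}propanoate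
Conditions: 2-methoxypropene, PPTS (5 mol%), CH2Cl2, 0 °C
Reagents that add atoms: 2-methoxypropene, COC(C)=C
Why: Acetonide formation across the syn-1,3-diol turns O8 into a non-leaving acetal oxygen, so the nitronate needed in step 11 cannot eliminate, lactonize through O8 or undergo retro-nitroaldol.

Step 10
Reactants: 16 acetonide silyl ether
Product: 17 methyl 3-acetoxy-2-{nitro[(4S,6R)-2,2,6-trimethyl-6-[(4Z)-4-methyl-6-oxohex-4-enoyl]-1,3-dioxan-4-yl]methyl}propanoate
Conditions: IBX (3 equiv), DMSO, rt
Reagents that add atoms: none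
Why: Oxidative desilylation: IBX in DMSO cleaves the primary triethylsilyl ether and oxidizes the liberated allylic alcohol in the same flask under neutral conditions that preserve the Z-enal, the acetonide and the nitro ester.

Step 11
Reactants: 17 Z-enal nitro ester
Product: 20 (6R,8S,10R,4Z)-13-acetoxy-8,10-(isopropylidenedioxy)-1-oxogermacra-4,7(11)-dien-12,6-olide, via macrocyclic nitroaldol adduct 18 (not isolated), via nitro lactone 19 (not isolated)
Conditions: chiral guanidine–bis(thiourea) catalyst (20 mol%), toluene, 2 mM, 0 °C to rt; then i-Pr2NEt (2 equiv), rt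
Reagents that add atoms: none
Why: Proposed new method: a macrocyclizing nitroaldol–lactonization–denitration cascade in which the hydrogen-bonded guanidinium nitronate at C7 adds reversibly to the Z-enal carbonyl (1,2-addition, since the β,β-disubstituted enal resists conjugate addition) to close the 10-membered ring, the aldolate is drained by 5-exo lactonization onto the methyl ester so the unfavourable equilibrium of a hindered nitronate addition is overcome, and base then removes HNO2 by E1cB through the lactone enolate, which can only give the C7=C11 butenolide (loss of acetate instead gives an α-methylene nitro lactone that acetate reopens by SN2' to the same product); the catalyst enantiomer is chosen to add to the enal face that gives 6R; the closest known chemistry is the intermolecular nitroaldol/lactonization/HNO2-elimination route from 3-nitropropanoates to butenolides and the macrocyclizing chromium-mediated allylation–lactonization used for germacranolides.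

Step 12
Reactants: 20 macrocyclic butenolide acetonide
Product: 21 (6R,8S,10R,4Z)-13-acetoxy-8,10-dihydroxy-1-oxogermacra-4,7(11)-dien-12,6-olide
Conditions: AcOH/H2O/THF (3:1:1), 40 °C
Reagents that add atoms: none
Why: Acid-catalyzed acetal hydrolysis frees both hydroxyls under non-basic conditions that spare the base-sensitive C6–H of the γ-alkenyl butenolide.

Step 13
Reactants: 21 macrocyclic diol
Product: 22 (6R,8S,10R,4Z)-13-acetoxy-10-hydroxy-8-(methacryloyloxy)-1-oxogermacra-4,7(11)-dien-12,6-olide
Conditions: methacryloyl chloride (1.5 equiv), pyridine, CH2Cl2, −20 to 0 °C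
Reagents that add atoms: methacryloyl chloride, CC(=C)C(=O)Cl
Why: Acylation: the secondary C8 alcohol reacts selectively over the hindered tertiary α-ketol hydroxyl under mild pyridine conditions.

Step 14
Reactants: 22 8-O-methacrylate
Product: 23 target CNP0115165.2
Conditions: Ac2O, Sc(OTf)3 (5 mol%), MeCN, −20 °C
Reagents that add atoms: acetic anhydride, CC(=O)OC(C)=O
Why: Sc(OTf)3-catalyzed acetylation esterifies the hindered tertiary alcohol under non-basic conditions, completing the target with all three stereocenters untouched.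

## Compound list

1 | methyl 3-nitropropanoate | COC(=O)CC[N+](=O)[O-] | starting material
2 | dilithium ester enolate/nitronate dianion of methyl 3-nitropropanoate (not isolated) | [Li+].[Li+].COC([O-])=CC=[N+]([O-])[O-] | intermediate
3 | methyl 2-(hydroxymethyl)-3-nitropropanoate (racemic) | COC(=O)C(CO)C[N+](=O)[O-] | intermediate
4 | methyl 3-acetoxy-2-(nitromethyl)propanoate (racemic) | COC(=O)C(COC(C)=O)C[N+](=O)[O-] | intermediate
5 | nerol, (2Z)-3,7-dimethylocta-2,6-dien-1-ol | CC(C)=CCC/C(C)=C\CO | starting material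
6 | neryl triethylsilyl ether | CC(C)=CCC/C(C)=C\CO[Si](CC)(CC)CC | intermediate
7 | secondary ozonide (3,3-dimethyl-1,2,4-trioxolane) of the distal alkene of 6 (not isolated) | CC1(C)OOC(CC/C(C)=C\CO[Si](CC)(CC)CC)O1 | intermediate
8 | (4Z)-4-methyl-6-(triethylsilyloxy)hex-4-enal | O=CCC/C(C)=C\CO[Si](CC)(CC)CC | intermediate
9 | ethyl vinyl ether | C=COCC | starting material
10 | (6Z)-2-ethoxy-6-methyl-8-(triethylsilyloxy)octa-1,6-dien-3-ol (racemic, not isolated) | C=C(OCC)C(O)CC/C(C)=C\CO[Si](CC)(CC)CC | intermediate
11 | (6Z)-3-hydroxy-6-methyl-8-(triethylsilyloxy)oct-6-en-2-one (racemic) | CC(=O)C(O)CC/C(C)=C\CO[Si](CC)(CC)CC | intermediate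
12 | (6Z)-6-methyl-8-(triethylsilyloxy)oct-6-ene-2,3-dione | CC(=O)C(=O)CC/C(C)=C\CO[Si](CC)(CC)CC | intermediate
13 | acetaldehyde | CC=O | starting material
14 | (3R,7Z)-3-hydroxy-3,7-dimethyl-4-oxo-9-(triethylsilyloxy)non-7-enal (C8 aldehyde, 10R) | O=CC[C@@](C)(O)C(=O)CC/C(C)=C\CO[Si](CC)(CC)CC | intermediate
15 | methyl (4S,6R,10Z)-2-(acetoxymethyl)-4,6-dihydroxy-6,10-dimethyl-3-nitro-7-oxo-12-(triethylsilyloxy)dodec-10-enoate (8S,10R; mixture at C7 and C11) | COC(=O)C(COC(C)=O)C([N+](=O)[O-])[C@@H](O)C[C@@](C)(O)C(=O)CC/C(C)=C\CO[Si](CC)(CC)CC | intermediate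
16 | methyl 3-acetoxy-2-{nitro[(4S,6R)-2,2,6-trimethyl-6-[(4Z)-4-methyl-6-(triethylsilyloxy)hex-4-enoyl]-1,3-dioxan-4-yl]methyl}propanoate | COC(=O)C(COC(C)=O)C([N+](=O)[O-])[C@@H]1C[C@@](C)(OC(C)(C)O1)C(=O)CC/C(C)=C\CO[Si](CC)(CC)CC | intermediate
17 | methyl 3-acetoxy-2-{nitro[(4S,6R)-2,2,6-trimethyl-6-[(4Z)-4-methyl-6-oxohex-4-enoyl]-1,3-dioxan-4-yl]methyl}propanoate | COC(=O)C(COC(C)=O)C([N+](=O)[O-])[C@@H]1C[C@@](C)(OC(C)(C)O1)C(=O)CC/C(C)=C\C=O | intermediate
18 | macrocyclic nitroaldol adduct (not isolated): 10-membered ring closed by the C6–C7 bond, 6R-hydroxy, C7 bearing NO2 and CH(CH2OAc)CO2Me, 8S,10R-acetonide, C1 ketone, 4Z-alkene | COC(=O)C(COC(C)=O)C1([N+](=O)[O-])[C@H](O)\C=C(C)/CCC(=O)[C@@]2(C)C[C@@H]1OC(C)(C)O2 | intermediate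
19 | nitro lactone (not isolated): 7-nitro-11,13-dihydro-12,6-olide of 18 with 13-acetoxy group and 8,10-acetonide | CC(=O)OCC1C(=O)O[C@@H]2\C=C(C)/CCC(=O)[C@@]3(C)C[C@H](OC(C)(C)O3)C12[N+](=O)[O-] | intermediate
20 | (6R,8S,10R,4Z)-13-acetoxy-8,10-(isopropylidenedioxy)-1-oxogermacra-4,7(11)-dien-12,6-olide | CC1(C)O[C@H]2C[C@@](C)(O1)C(=O)CC/C(C)=C\[C@H]3OC(=O)C(COC(C)=O)=C23 | intermediate
21 | (6R,8S,10R,4Z)-13-acetoxy-8,10-dihydroxy-1-oxogermacra-4,7(11)-dien-12,6-olide | O[C@H]1C[C@@](C)(O)C(=O)CC/C(C)=C\[C@H]2OC(=O)C(COC(C)=O)=C12 | intermediate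
22 | (6R,8S,10R,4Z)-13-acetoxy-10-hydroxy-8-(methacryloyloxy)-1-oxogermacra-4,7(11)-dien-12,6-olide | C=C(C)C(=O)O[C@H]1C[C@@](C)(O)C(=O)CC/C(C)=C\[C@H]2OC(=O)C(COC(C)=O)=C12 | intermediate
23 | CNP0115165.2, (6R,8S,10R,4Z)-10,13-diacetoxy-8-(methacryloyloxy)-1-oxogermacra-4,7(11)-dien-12,6-olide | C=C(C)C(=O)O[C@H]1C[C@@](C)(OC(C)=O)C(=O)CC/C(C)=C\[C@H]2OC(=O)C(COC(C)=O)=C12 | target

## Step count and risks

Total step count: 14 (two steps for nitro ester 4, twelve in the main line).
Longest linear sequence: 12 steps (steps 3 to 14, from nerol).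

The three steps most likely to fail:

**Step 11 (proposed new cascade).** The ring closure needs a fully substituted nitronate to add to an enal while forming a 10-membered ring. Competing paths are 5-ring nitroaldol onto the C1 ketone, loss of HNO2 before lactonization (which can give the wrong alkene geometry), and formation of the 6S epimer. The C6 configuration rests on catalyst control that is untested here.
Fallback with known chemistry: it sets out from 16 and comes back at 20. A Nef reaction (aqueous TiCl3, NH4OAc, THF) converts the secondary nitro group of 16 into a ketone and gives the β-keto ester F1. Tf2O, Et3N and LiOTf in CH2Cl2 at −78 °C give the (Z)-enol triflate F2, with the triflate cis to the ester. IBX in DMSO, as in step 10, gives the enal triflate F3. A Nozaki–Hiyama–Kishi macrocyclization (CrCl2, catalytic NiCl2, DMSO, high dilution, with a chiral sulfonamide ligand if the substrate bias at C6 is poor) forms the C6–C7 bond, and the chromium alkoxide lactonizes onto the cis ester to give 20.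

**Step 7 (acetaldehyde aldol on the diketone).** Risks are attack at the C1 carbonyl instead of the acetyl carbonyl, moderate enantioselectivity, and further aldol or retro-aldol of the β-hydroxy aldehyde.
Fallback: it sets out from 12 and comes back at 14. A Mukaiyama aldol with 1-(tert-butylthio)-1-(trimethylsilyloxy)ethene, catalyzed by Cu(OTf)2 and 2,2'-isopropylidenebis(4-tert-butyl-2-oxazoline) (10 mol%, ligand enantiomer chosen for 10R), chelates the diketone and adds at the acetyl carbonyl to give the silyl ether thioester F4. Work-up with 1 M HCl gives the hydroxy thioester F5. Fukuyama reduction (Et3SiH, palladium on carbon, acetone) gives 14.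

**Step 8 (asymmetric nitroaldol with the branched nitro ester).** Risks are low facial control with a β-branched, functionalized nitroalkane, and a follow-on 5-ring nitroaldol of the product nitronate onto the C1 ketone.
Fallback: it sets out from 14 and 4 and comes back at 15. A tetramethylguanidine-catalyzed nitroaldol (THF, −40 °C) gives the C8-epimeric nitro alcohol F6. Dess–Martin oxidation gives the α-nitro ketone F7. Asymmetric transfer hydrogenation with RuCl(p-cymene)(TsDPEN) in HCO2H/Et3N (catalyst enantiomer chosen for 8S) then sets C8 by reduction instead of by C–C bond formation and returns 15.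

Further compounds
F1 | step 11 | β-keto ester: methyl 2-(acetoxymethyl)-3-oxo-3-[(4S,6R)-2,2,6-trimethyl-6-[(4Z)-4-methyl-6-(triethylsilyloxy)hex-4-enoyl]-1,3-dioxan-4-yl]propanoate | COC(=O)C(COC(C)=O)C(=O)[C@@H]1C[C@@](C)(OC(C)(C)O1)C(=O)CC/C(C)=C\CO[Si](CC)(CC)CC
F2 | step 11 | (Z)-enol triflate of F1 (triflate cis to the methyl ester) | COC(=O)/C(COC(C)=O)=C(\OS(=O)(=O)C(F)(F)F)[C@@H]1C[C@@](C)(OC(C)(C)O1)C(=O)CC/C(C)=C\CO[Si](CC)(CC)CC
F3 | step 11 | enal triflate: F2 with the silyloxymethyl end oxidized to the Z-enal | COC(=O)/C(COC(C)=O)=C(\OS(=O)(=O)C(F)(F)F)[C@@H]1C[C@@](C)(OC(C)(C)O1)C(=O)CC/C(C)=C\C=O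
F4 | step 7 | S-tert-butyl (3R,7Z)-3,7-dimethyl-4-oxo-9-(triethylsilyloxy)-3-(trimethylsilyloxy)non-7-enethioate | CC(C)(C)SC(=O)C[C@@](C)(O[Si](C)(C)C)C(=O)CC/C(C)=C\CO[Si](CC)(CC)CC
F5 | step 7 | S-tert-butyl (3R,7Z)-3-hydroxy-3,7-dimethyl-4-oxo-9-(triethylsilyloxy)non-7-enethioate | CC(C)(C)SC(=O)C[C@@](C)(O)C(=O)CC/C(C)=C\CO[Si](CC)(CC)CC
F6 | step 8 | C8-epimeric mixture of nitro alcohol 15 (10R fixed; C7, C8, C11 mixed) | COC(=O)C(COC(C)=O)C([N+](=O)[O-])C(O)C[C@@](C)(O)C(=O)CC/C(C)=C\CO[Si](CC)(CC)CC
F7 | step 8 | α-nitro ketone: methyl (6R,10Z)-2-(acetoxymethyl)-6-hydroxy-6,10-dimethyl-3-nitro-4,7-dioxo-12-(triethylsilyloxy)dodec-10-enoate | COC(=O)C(COC(C)=O)C([N+](=O)[O-])C(=O)C[C@@](C)(O)C(=O)CC/C(C)=C\CO[Si](CC)(CC)CC
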